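Late in both runs the electrophile readings keep falling while the target readings sink, so I keep the books on the electrophile, the reagent charged in this flask in the smaller amount.

the same everywhere: electrophile 0.099 M; solid base 0.109 M
- Saturday's: nucleophile 0.065 M; run made earlier
- Thursday's: nucleophile 0.097 M; run made earlier
- flask: nucleophile 0.129 M; time 40 min

| run | time / min | electrophile / % | target / % |
|---|---|---|---|
| Saturday's | 3.00 | 83 | 13 |
| Saturday's | 8.00 | 71 | 17 |
| Saturday's | 15.0 | 59 | 14 |
| Saturday's | 25.0 | 50 | 12 |
| Thursday's | 2.00 | 80 | 15 |
| Thursday's | 4.00 | 72 | 21 |
| Thursday's | 10.0 | 51 | 22 |
| Thursday's | 25.0 | 29 | 19 |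

(standard deviation of a reading: 2 percentage points)
- as a solid, counted per litre of solution: solid base
- at the start none of the solid base is in solution
- the earlier runs do not show how much of nucleophile is bound; that part of a forecast is a guess
- part of the electrophile that has reacted at 40 min
- share of free nucleophile in free nucleophile and protonated nucleophile together, at 40 min

Suppose the missing electrophile sits in a side product holding two units. Attacks by nucleophile, as a share of electrophile charged, are then half of reacted plus target. Suppose too that each attack costs two nucleophiles, one consumed and one parked as protonated nucleophile. Spare nucleophile at the last readings is then 0.00362 M on Saturday and 0.00790 M on Thursday: both runs are near a ceiling. For this flask that is 65.2%, the attack ceiling: half the nucleophile charge over the electrophile charge.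

If target ends near Thursday's last reading of 19%, finishing the electrophile takes attacks worth 59.5% of the charge, below the ceiling, with 0.0112 M spare. Thursday's last stretch reads, with its scatter, a log slope of 2.17 /M/min per spare nucleophile. Integrating that slope, with spare equal to 0.0112 M plus c(electrophile), leaves 5.81%, so I commit to 94.2% reacted, 56.6% attacks and 0.0169 M spare.

The weak link is calling all spare free. Thursday's late attack rate over its earliest slope reads 79.5% of spare as free, so my share is 19.4%.

The forecast said 92% and 68%, holding that “nucleophile is being tied up as protonated salt by released acid, then slowly freed as solid base dissolves”. The flask gives 90.2% and 14.9%.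

    electrophile + nucleophile → acid set free + target (k = 0.0230 /M/s)
    nucleophile + acid set free ⇌ protonated nucleophile, settled at all times (K = 47000 /M)
    acid set free + free base ⇌ salt of the base (K = 16.0 /M, k = 0.210 /M/s)
    electrophile + target → side product (k = 0.0190 /M/s)
    solid base ⇌ free base, rate k5*(cs5 - [free base]) while solid is left; crystals form when [free base] > cs5 (solubility = 13.0 mM, k = 0.0120 /s)
    nucleophile ⇌ dormant form (K = 0.700, k = 0.00260 /s)

In this flask attacks reach 56.6% of the electrophile charged, against the ceiling of 65.2%, leaving 0.0170 M spare, and the dormant form holds 0.00739 M of it. With 0.032 M of nucleophile the ceiling is 16.2%; twice that, less its 1.45% of target, is 30.9%. That flask reacts 31.1% of its electrophile, slightly past the count, with 8.01 × 10⁻⁴ M of acid set free and 1.58 × 10⁻⁴ M of salt of the base unparked, and of its nucleophile, the limiting reagent there, 1.3% is left.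

The numbers in the tables were computed with constants of no real substance; noise was put on by code.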